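**Numbering used throughout (xenicane numbering):** acetal carbon C1, ring oxygen O2, enol-ether carbons C3 and C4, ring-fusion carbons C4a and C11a, then C5, C6, C7 (methyl C18, OH), C8, C9, C10, C11 (=C19H2) around the nine-membered ring; side chain C12, C13 (OAc), C14, C15 (epoxide).

## Analysis of the target

Compound 38 is a xenicane: a 2-acetoxy-3,4-dihydro-2H-pyran (O2, C1, C3, C4, C4a, C11a) trans-fused through C4a–C11a to a cyclononane that carries an exocyclic C11=C19 methylene, a tertiary C7 carbinol and a cis C8–C9 epoxide. C4 bears a four-carbon chain with acetates at C12 and C13 and a trisubstituted C14–C15 epoxide. The nine stereocentres (1R,4aS,7S,8R,9R,11aR,12R,13R,14R) form three groups: the acetal/ring-fusion triad (H-4a and H-11a trans, C1 acetate trans to the C11 branch), the C7–C9 array (hydroxyl syn to the epoxide oxygen), and the side chain (C12/C13 anti, C13/C14 anti), which is remote from the ring centres. The sensitive groups are the α-acetoxy enol acetal, the C3=C4 enol ether with an allylic C12 acetate (it ionises readily under acid), both epoxides and three base-labile acetates, so the end of the synthesis must avoid acid and strong base. The main difficulties are the nine-membered carbocycle, for which direct cyclisation is entropically and enthalpically poor, and a dihydropyran in which two aldehyde-level carbons (C1 and C3) must be told apart. The strategy rests on C11 (as a ketone), C10, C9 and the C7-methyl C7=C8 olefin. Together they form a 5-methylcyclonon-4-enone, which is the product of a [3,3] shift of a 2-methylene-7-methyl-7-vinyloxepane, so the ring can be grown from an easily made seven-membered lactone instead of being cyclised.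

## Retrosynthetic reasoning

**38 ⇒ 37 (C8–C9 epoxide).** The epoxide is removed last. In 37 the tertiary C7 hydroxyl is the only free hydroxyl and is allylic to the Z C8=C9 olefin, so a vanadium-catalysed, hydroxyl-directed epoxidation should place oxygen syn to the carbinol and spare the enol ether and the exocyclic methylene. Doing it last keeps the epoxy alcohol away from organolithium, hydride and fluoride.

**37 ⇒ 35 (three C–O acyl bonds, C1 acetal).** The acetoxy acetal cannot pass through organometallic steps. It also cannot be made at the end by acid-catalysed exchange of an alkyl acetal, because the enol ether with its allylic C12 oxygen and the epoxides would not survive. C1 is therefore carried as a silyl acetal. Buffered fluoride releases the lactol together with the C13 and C7 hydroxyls, and one acetylation installs all three acetates.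

**35 ⇒ 26 + 33 (C4–C12).** Cutting this bond brings in the whole side chain with C13 and C14 already set, leaving only C12 to control. Forward, bromine–lithium exchange on 26 and Felkin–Anh addition to the α-silyloxy aldehyde 33 should give the 12,13-anti carbinol.

**33 ⇒ 27 (side chain).** C13 comes from the chiral pool: the formyl carbon of 27 becomes C14 by Wittig olefination and the CH2O carbon becomes C12. C14 is set by a reagent-controlled epoxidation, because hydroxyl-directed epoxidation of this olefin type would give the unwanted syn (threo) relationship.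

**26 ⇒ 24 ⇒ 22 (C4–Br, C3=C4).** The bromide comes from enol ether 24 by bromination and dehydrobromination. Enol ether 24 is not made by closing two acetals, because that would not decide which carbon becomes the enol-ether carbon, and the diene-conjugated C1=C11a isomer would be favoured at equilibrium. In lactone 22 the C3 carbon is instead at the acid level and C1 at the acetal level; after reduction only C3 bears a leaving group, so dehydration must give C3=C4.

**22 ⇒ 21 ⇒ 19 ⇒ 18 ⇒ 16 (C7–O, O2–C1, C3 oxidation level).** The C7 carbinol and the C8=C9 olefin come from the C7=C8 olefin of 19 by a singlet-oxygen ene reaction. This is placed after all aqueous acid steps (a tertiary allylic alcohol would not tolerate them) and before any enol ether exists. Hydroxy lactone 19 is the ring tautomer of the aldehydo acid set free from 18, and 18 comes from 16 by hydrolysis of the more labile acyclic acetal and oxidation.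

**16 ⇒ 15 ⇒ 13 (C11=C19; C9–C10 and C10–C11).** Methylenation of ketone 15 gives 16. Ketone 15 is disconnected by the retro-[3,3] shift to the enol ether of lactone 13. Two skeletal bonds and the nine-membered ring come from one operation on a seven-membered ring, and no stereocentre is at stake.

**13 ⇒ 12 ⇒ 11 ⇒ 9 (C11–O–C7, C7–C8, ring cleavage).** The lactone comes from hydroxy acid 12, made by vinyl addition to the methyl ketone of 11. Keto acid 11 comes from ozonolysis of the trisubstituted olefin of cyclohexene 9, which delivers the C7 ketone and the C11 carboxyl with C4a and C11a already in place.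

**9 ⇒ 7 ⇒ 6 ⇒ 4 + 5; 4 ⇒ 1 + 2.** The cyclohexene is a Diels–Alder adduct of diene 4 and acrolein 5. Organocatalysis sets C11a, epimerisation next to the formyl group gives the trans relationship, and a one-carbon homologation supplies C3. Diene 4 is the Wittig product of 1 and 2.

## Alternatives that were turned down

**Alternative 1:** The dihydropyran is cut across O2–C1 and C4a–C11a into an oxadiene and an enol ether, with the nine-membered ring still open. Forward, an oxadiene generated in the flask by Knoevenagel condensation would be trapped in an endo-selective hetero-Diels–Alder reaction catalysed by a bis(oxazoline) complex of divalent copper, giving the ester-substituted methoxy-dihydropyran A1.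
- For it: C1, C4a and C11a are set in one catalytic, convergent step, and the C4 ester makes the enol ether robust. On the pyran it is clearly stronger than the chosen route, which spends steps 10, 11 and 13–15 on it.
- Against it: from A1 the nine-membered ring must still be closed by a true medium-ring cyclisation of two side arms, the least favourable way to a cyclononane. Neither the C7 carbinol nor the methylene is in place, the C4 ester must later be rebuilt into the C12–C15 chain, and the methyl acetal must be exchanged for acetate on an acid-labile end product.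
- Comparison: the chosen strategy gives up the short pyran construction and in return replaces the cyclisation by a ring expansion of a seven-membered lactone.

**Alternative 2:** Only C–O bonds are disconnected: the C7–O bond and the C8–C9 epoxide lead back to a C7=C8 olefin in the finished bicyclic skeleton. Forward, dye-sensitised photooxygenation gives the C7 hydroperoxide with shift of the olefin, and a titanium alkoxide in the same flask passes the distal peroxide oxygen to the new olefin, giving the syn epoxy carbinol A2.
- For it: one operation instead of two (steps 12 and 24 here), and the intramolecular oxygen transfer guarantees the syn relationship. On step economy at C7–C9 it is stronger.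
- Against it: it is a tactic for the last three stereocentres and presupposes the nine-membered ring, which is the real problem. With the enol ether present, photooxygenation must distinguish C7=C8 from C3=C4, which in A2 is tamed only by a C4 ester that then has to be converted into the side chain in the presence of the epoxy alcohol.
- Comparison: the chosen route uses the same ene reaction but earlier, before an enol ether exists, and it also supplies the ring.

**Alternative 3:** The C4a–C11a bond is cut, relating the carbocycle to a thirteen-membered allylic lactone whose ester C–O bond is O2–C3. Forward, enolisation and O-silylation give a silyl ketene acetal whose [3,3] shift contracts the ring to the vinyl acid A3.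
- For it: the ring-fusion bond and both of its stereocentres are made in the ring-forming event, and the C7 oxygen, the C8=C9 olefin and the methylene are already present. On stereocentres made in the key step it is stronger, since the chosen key step makes none.
- Against it: it needs a thirteen-membered lactone with a Z olefin and a quaternary carbinol, closed by macrolactonisation. Chair versus boat and enolate geometry in a macrocycle are both uncertain, so the C4a/C11a relationship is not secure. The C7 centre must be set separately, and A3 has C1 as an acid and C3–C4 as a vinyl group, so the pyran still needs redox adjustment.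
- Comparison: the chosen key step cannot fail stereochemically, and its precursor is reached in seven steps.

Key step: step 8

## Route

Remark: C7 in 12–14 and C1 in 19–36 are carried as epimer mixtures, because C7 is flattened in step 8 and C1 equilibrates at the lactol stage before step 23 fixes it. The C7=C8 olefin of 15 is assumed to be Z.

Step 1
Reactants: 1 methacrolein; 2 (1,3-dioxolan-2-ylmethyl)triphenylphosphonium bromide
Product: 4 2-[(1E)-3-methylbuta-1,3-dien-1-yl]-1,3-dioxolane, via E/Z diene mixture 3 (not isolated)
Conditions: KOtBu, THF, 0 → 23 °C; then I2 (2 mol %), CH2Cl2, daylight, 23 °C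
Reagents that add atoms: none
Why: Wittig olefination gives the dienyl acetal as an E/Z mixture; iodine-catalysed equilibration converts it into the E isomer, the only one that reaches the s-cis geometry needed in step 2.

Step 2
Reactants: 4 2-[(1E)-3-methylbuta-1,3-dien-1-yl]-1,3-dioxolane; 5 acrolein
Product: 6 cis-(1R,2S)-2-(1,3-dioxolan-2-yl)-4-methylcyclohex-3-ene-1-carbaldehyde
Conditions: (5S)-5-benzyl-2,2,3-trimethylimidazolidin-4-one hydrochloride (20 mol %), MeCN/H2O 95:5, −20 °C
Reagents that add atoms: none
Why: Iminium-catalysed Diels–Alder reaction in which the methyl group ("para") and the acetal-bearing terminus ("ortho") direct the same regiochemistry and the endo mode gives the cis adduct; the benzyl group of the (5S) catalyst screens one face of the iminium ion, so that C11a should form with the configuration that becomes 11aR in 38. The minor exo (trans) adduct is removed here, because after step 3 it would be the enantiomer of 7.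

Step 3
Reactants: 6 cis aldehyde
Product: 7 trans-(1S,2S)-2-(1,3-dioxolan-2-yl)-4-methylcyclohex-3-ene-1-carbaldehyde
Conditions: DBU (0.2 equiv), CH2Cl2, 23 °C
Reagents that add atoms: none
Why: Base-mediated epimerisation through the enolate at the formyl-bearing carbon (C4a) gives the diequatorial trans isomer under thermodynamic control; C11a carries no acidic hydrogen and is unchanged.

Step 4
Reactants: 7 trans aldehyde
Product: 9 2-[(1R,6R)-6-(2,2-dimethoxyethyl)-3-methylcyclohex-2-en-1-yl]-1,3-dioxolane, via methyl enol ether 8 (not isolated)
Conditions: Ph3P(CH2OMe)Cl, KN(SiMe3)2, THF, −78 → 0 °C; then MeOH, PPTS (cat.), 23 °C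
Reagents that add atoms: (methoxymethyl)triphenylphosphonium chloride [Cl-].COC[P+](c1ccccc1)(c1ccccc1)c1ccccc1; methanol CO
Why: Wittig homologation adds C3, and acid-catalysed addition of methanol to the enol ether, which is much faster than exchange of the dioxolane, gives the dimethyl acetal. C3 (acyclic acetal) and C1 (cyclic acetal) are thereby differentiated for step 10.

Step 5
Reactants: 9 cyclohexene bis-acetal
Product: 11 (2S,3R)-3-(2,2-dimethoxyethyl)-2-(1,3-dioxolan-2-yl)-6-oxoheptanoic acid, via keto aldehyde 10 (not isolated)
Conditions: O3, CH2Cl2, −78 °C; PPh3; then NaClO2, NaH2PO4, 2-methylbut-2-ene, t-BuOH/H2O, 0 °C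
Reagents that add atoms: ozone [O-][O+]=O; sodium chlorite [Na+].[O-]Cl=O
Why: Ozonolysis with reductive work-up cleaves C7=C11 into the C7 methyl ketone and the C11 aldehyde; the aldehyde, prone to β-elimination of an acetal oxygen, is oxidised at once under buffered Pinnick conditions, which leave both acetals and C11a intact.

Step 6
Reactants: 11 keto acid
Product: 12 (2S,3R)-3-(2,2-dimethoxyethyl)-2-(1,3-dioxolan-2-yl)-6-hydroxy-6-methyloct-7-enoic acid (both C6 epimers; C6 = C7 of the target)
Conditions: CH2=CHMgBr (3.2 equiv), CeCl3, THF, −78 → 0 °C
Reagents that add atoms: vinylmagnesium bromide C=C[Mg]Br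
Why: The first equivalent forms the unreactive carboxylate and the organocerium species adds 1,2 to the methyl ketone without enolisation; the configuration of the new carbinol is immaterial because it is erased in step 8.

Step 7
Reactants: 12 hydroxy acid
Product: 13 (3S,4R)-4-(2,2-dimethoxyethyl)-3-(1,3-dioxolan-2-yl)-7-ethenyl-7-methyloxepan-2-one (both C7 epimers)
Conditions: DCC, DMAP, DMAP·HCl, CHCl3, 60 °C, slow addition (final 2 mM)
Reagents that add atoms: none
Why: Carbodiimide lactonisation under Keck conditions (Steglich-type acyl transfer); the DMAP/DMAP·HCl buffer suppresses N-acylurea formation so that the slow acylation of the tertiary allylic hydroxyl can compete, and the fully substituted carbinol carbon favours seven-membered closure.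

Step 8
Reactants: 13 seven-membered lactone
Product: 15 (4Z,8R,9S)-8-(2,2-dimethoxyethyl)-9-(1,3-dioxolan-2-yl)-5-methylcyclonon-4-en-1-one, via 2-methylidene oxepane 14 (not isolated)
Conditions: Cp2TiMe2 (2.2 equiv), toluene, 70 °C, dark; filtration through basic Al2O3 (pentane, 1 % Et3N); then o-xylene, Et3N (0.1 equiv), 170 °C, sealed tube
Reagents that add atoms: dimethyltitanocene C[Ti](C)(C1C=CC=C1)C1C=CC=C1
Why: Cp2TiMe2 loses methane on heating to give a titanium methylidene, which converts the lactone carbonyl through an oxatitanacyclobutane into the exocyclic enol ether 14, adding C10 without base so that the acidic C11a–H is not touched. After removal of titanium residues, which would isomerise 14 or methylenate the product, 14 is an allyl vinyl ether (C10=C11–O–C7–C8=C9) and rearranges thermally by a [3,3] sigmatropic shift. The closest known reaction type is the Claisen ring expansion of 2-methylene-6-vinyltetrahydropyrans to cyclooct-4-enones, here taken one ring size up. The nine-membered ring is not closed by cyclisation: C9–C10 forms while C7–O breaks in a bridged, chair-like six-atom transition state in which the tether C6–C5–C4a–C11a spans two axial positions, so the oxepane grows by two atoms. With C6 axial on C7, C6 and C9 end up cis on the new olefin, giving the Z-cyclononene. No stereocentre is created; C4a and C11a are spectators and the quaternary C7 is destroyed, so both C7 epimers of 13 converge on one ketone. The selectivity needed is methylenation of the lactone carbonyl in the presence of two acetals and the vinyl group, and a shift that outruns migration of the enol ether double bond into the ring; the alumina filtration and amine-buffered thermolysis are there to secure the latter.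

Step 9
Reactants: 15 cyclononenone
Product: 16 2-[(5Z)-9-(2,2-dimethoxyethyl)-6-methyl-2-methylidenecyclonon-5-en-1-yl]-1,3-dioxolane (ring centres as in 15)
Conditions: Cp2TiMe2 (3 equiv), toluene, 70 °C, dark
Reagents that add atoms: dimethyltitanocene C[Ti](C)(C1C=CC=C1)C1C=CC=C1
Why: Petasis methylenation of the ketone installs C19; the non-basic titanium methylidene avoids epimerisation at C11a and β-elimination of the acetal that a phosphorus ylide could cause.

Step 10
Reactants: 16 diene bis-acetal
Product: 18 [(4Z)-9-(1,3-dioxolan-2-yl)-5-methyl-8-methylidenecyclonon-4-en-1-yl]acetic acid (ring centres as in 15), via aldehyde 17 (not isolated)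
Conditions: AcOH/THF/H2O 3:1:1, 23 °C; then NaClO2, NaH2PO4, 2-methylbut-2-ene, t-BuOH/H2O, 0 °C
Reagents that add atoms: water O; sodium chlorite [Na+].[O-]Cl=O
Why: The acyclic dimethyl acetal hydrolyses far faster than the dioxolane, so only C3 is unmasked, and Pinnick oxidation raises it to the acid level. This difference in oxidation level between C3 and C1 later decides which carbon becomes the enol-ether carbon.

Step 11
Reactants: 18 acid
Product: 19 trans-fused hydroxy lactone (C3 lactone carbonyl; O2; C1 lactol as both epimers; Z C7=C8 olefin; C11 methylidene)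
Conditions: HCl (1 M aq.), THF, 23 °C
Reagents that add atoms: water O
Why: Hydrolysis of the dioxolane frees the C1 aldehyde, which is captured by the neighbouring carboxyl group as the six-membered lactol-lactone (ring tautomer of the aldehydo acid); this closes the O2–C1 bond and keeps the concentration of the epimerisable β,γ-unsaturated aldehyde low.

Step 12
Reactants: 19 hydroxy lactone
Product: 21 (7S)-7-hydroxy lactone with Z C8=C9 olefin, via allylic hydroperoxide 20 (not isolated)
Conditions: O2, tetraphenylporphyrin (cat.), hν (visible), CH2Cl2, −20 °C; then PPh3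
Reagents that add atoms: dioxygen O=O
Why: Schenck ene reaction: singlet oxygen bonds to C7 of the trisubstituted olefin and takes a C9 hydrogen suprafacially from the more crowded side of the double bond, shifting the olefin to C8=C9; the diene-like transition state fits the ring only in its cisoid form, so the Z olefin is expected, and attack on the outer face of the cyclononene in the trans-fused bicycle should give 7S. The 1,1-disubstituted C11=C19 olefin reacts far more slowly, and the phosphine reduces the hydroperoxide.

Step 13
Reactants: 21 allylic alcohol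
Product: 22 bis(triethylsilyl) derivative (C1–OSiEt3 silyl acetal; C7–OSiEt3)
Conditions: Et3SiOTf (2.5 equiv), 2,6-lutidine, CH2Cl2, −78 → 0 °C
Reagents that add atoms: triethylsilyl trifluoromethanesulfonate CC[Si](CC)(CC)OS(=O)(=O)C(F)(F)F
Why: Silylation of the lactol hydroxyl gives a C1 silyl acetal that can later be opened by fluoride without acid, and silylation of the tertiary C7 hydroxyl removes the only acidic hydrogen before steps 14, 15 and 22.

Step 14
Reactants: 22 silyloxy lactone
Product: 24 2-silyloxy-3,4-dihydro-2H-pyran (C3=C4 enol ether; C1–OSiEt3; C7–OSiEt3), via lactol 23 (not isolated)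
Conditions: i-Bu2AlH, CH2Cl2, −78 °C; potassium sodium tartrate (aq.); then MsCl, Et3N, CH2Cl2, 0 → 40 °C
Reagents that add atoms: none
Why: Hydride reduction of the lactone stops at the lactol at −78 °C, and sulfonylation of the anomeric hydroxyl followed by loss of the C4 hydrogen gives the enol ether; because only C3 carries a leaving group, C1 must remain the acetal carbon.

Step 15
Reactants: 24 enol ether
Product: 26 4-bromo enol ether, via dibromide 25 (not isolated)
Conditions: Br2 (1.0 equiv), CH2Cl2, −78 °C; then DBU, −78 → 23 °C
Reagents that add atoms: bromine BrBr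
Why: The enol ether is by far the most electron-rich of the three olefins and should take up one equivalent of bromine selectively at −78 °C; base then expels the anomeric bromide together with the C4 hydrogen (bromination–dehydrobromination of dihydropyrans).

Step 16
Reactants: 27 (R)-2,2-dimethyl-1,3-dioxolane-4-carbaldehyde
Product: 28 (S)-2,2-dimethyl-4-(2-methylprop-1-en-1-yl)-1,3-dioxolane
Conditions: i-PrPPh3I, n-BuLi, THF, −78 → 0 °C
Reagents that add atoms: isopropyltriphenylphosphonium iodide [I-].CC(C)[P+](c1ccccc1)(c1ccccc1)c1ccccc1
Why: Wittig olefination with the non-stabilised ylide at low temperature is faster than enolisation of the α-alkoxy aldehyde, so the stereocentre (future C13) is kept; the ylide supplies C15 and its two methyl groups.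

Step 17
Reactants: 28 alkene acetonide
Product: 29 (S)-4-methylpent-3-ene-1,2-diol
Conditions: AcOH/H2O 4:1, 40 °C
Reagents that add atoms: none
Why: Acetonide hydrolysis is done before the acid-sensitive trisubstituted epoxide exists.

Step 18
Reactants: 29 diol
Product: 30 (S)-1,2-bis(tert-butyldimethylsilyloxy)-4-methylpent-3-ene
Conditions: t-BuMe2SiCl, imidazole, DMF, 23 °C
Reagents that add atoms: tert-butyldimethylsilyl chloride CC(C)(C)[Si](C)(C)Cl
Why: Standard bis-silylation; the bulky silyl ether at C13 is what later enforces Felkin–Anh addition.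

Step 19
Reactants: 30 bis-silyl ether
Product: 31 (S)-2-(tert-butyldimethylsilyloxy)-4-methylpent-3-en-1-ol
Conditions: HF·pyridine, pyridine, THF, 0 °C
Reagents that add atoms: none
Why: The unhindered primary silyl ether is cleaved much faster than the secondary allylic one, freeing C12–OH for oxidation.

Step 20
Reactants: 31 homoallylic alcohol
Product: 32 (2R)-2-(tert-butyldimethylsilyloxy)-2-[(2R)-3,3-dimethyloxiran-2-yl]ethan-1-ol
Conditions: 1,2:4,5-di-O-isopropylidene-β-D-erythro-2,3-hexodiulo-2,6-pyranose (30 mol %), KHSO5 (as 2KHSO5·KHSO4·K2SO4), K2CO3, Bu4NHSO4, MeCN/CH2(OMe)2/aq. Na2B4O7, 0 °C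
Reagents that add atoms: potassium peroxymonosulfate [K+].[O-]S(=O)(=O)OO
Why: Shi epoxidation of the trisubstituted olefin under reagent control; the spiro transition-state model of the D-fructose-derived ketone predicts the (R) oxirane carbon (C14), i.e. the 13,14-anti isomer, which hydroxyl-directed epoxidation of this olefin type would not give.

Step 21
Reactants: 32 epoxy alcohol
Product: 33 (2S)-2-(tert-butyldimethylsilyloxy)-2-[(2R)-3,3-dimethyloxiran-2-yl]acetaldehyde
Conditions: Dess–Martin periodinane, NaHCO3, CH2Cl2, 0 °C
Reagents that add atoms: none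
Why: Buffered, non-basic oxidation of the primary alcohol; the α-silyloxy aldehyde is used crude to avoid epimerisation at C13.

Step 22
Reactants: 26 4-bromo enol ether; 33 epoxy aldehyde
Product: 35 (12R,13R,14R) C12 carbinol (C13–OSiMe2t-Bu; C1 and C7 triethylsilyl ethers), via vinyllithium 34 (not isolated)
Conditions: t-BuLi (2.1 equiv), Et2O, −78 °C; then 33, −78 °C; NH4Cl (aq.)
Reagents that add atoms: none
Why: Bromine–lithium exchange gives the β-lithio enol ether, which adds to the aldehyde; with a bulky silyl ether and non-chelating lithium, Felkin–Anh attack anti to the α-silyloxy group should give the 12,13-anti (12R) carbinol.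

Step 23
Reactants: 35 carbinol
Product: 37 1,12,13-triacetate with free C7 hydroxyl (1R), via tetraol 36 (not isolated)
Conditions: Bu4NF, AcOH, THF, 0 → 23 °C; then Ac2O, pyridine, DMAP (cat.), CH2Cl2, 0 °C
Reagents that add atoms: acetic anhydride CC(=O)OC(C)=O
Why: Buffered fluoride removes all three silyl groups without acid, and acetylation then takes the lactol and the two secondary hydroxyls while the tertiary C7 hydroxyl stays free. The lactol anomerises, and acylation on the less hindered side, trans to the C11a–C11 bond, is expected to give the 1R acetate.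

Step 24
Reactants: 37 triacetate
Product: 38 target (1R,4aS,7S,8R,9R,11aR,12R,13R,14R)
Conditions: VO(acac)2 (5 mol %), t-BuOOH, CH2Cl2, 0 → 23 °C
Reagents that add atoms: tert-butyl hydroperoxide CC(C)(C)OO
Why: Hydroxyl-directed epoxidation: the tertiary allylic C7 hydroxyl, now the only free hydroxyl, binds vanadium and delivers oxygen to the syn face of the Z C8=C9 olefin, giving the cis epoxide syn to the carbinol (8R,9R); the undirected enol ether and exocyclic methylene should react much more slowly.

## Compound list

1 | methacrolein | CC(=C)C=O | starting material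
2 | (1,3-dioxolan-2-ylmethyl)triphenylphosphonium bromide | [Br-].C1COC(C[P+](c2ccccc2)(c2ccccc2)c2ccccc2)O1 | starting material
3 | 2-(3-methylbuta-1,3-dien-1-yl)-1,3-dioxolane, E/Z mixture | CC(=C)C=CC1OCCO1 | intermediate
4 | 2-[(1E)-3-methylbuta-1,3-dien-1-yl]-1,3-dioxolane | CC(=C)/C=C/C1OCCO1 | intermediate
5 | acrolein | C=CC=O | starting material
6 | cis-(1R,2S)-2-(1,3-dioxolan-2-yl)-4-methylcyclohex-3-ene-1-carbaldehyde | CC1=C[C@H](C2OCCO2)[C@H](C=O)CC1 | intermediate
7 | trans-(1S,2S)-2-(1,3-dioxolan-2-yl)-4-methylcyclohex-3-ene-1-carbaldehyde | CC1=C[C@H](C2OCCO2)[C@@H](C=O)CC1 | intermediate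
8 | trans-2-[6-(2-methoxyethenyl)-3-methylcyclohex-2-en-1-yl]-1,3-dioxolane (E/Z enol ether, ring centres as in 7) | CC1=C[C@H](C2OCCO2)[C@@H](C=COC)CC1 | intermediate
9 | 2-[(1R,6R)-6-(2,2-dimethoxyethyl)-3-methylcyclohex-2-en-1-yl]-1,3-dioxolane | CC1=C[C@H](C2OCCO2)[C@@H](CC(OC)OC)CC1 | intermediate
10 | 3-(2,2-dimethoxyethyl)-2-(1,3-dioxolan-2-yl)-6-oxoheptanal (centres as in 11) | CC(=O)CC[C@H](CC(OC)OC)[C@H](C=O)C1OCCO1 | intermediate
11 | (2S,3R)-3-(2,2-dimethoxyethyl)-2-(1,3-dioxolan-2-yl)-6-oxoheptanoic acid | CC(=O)CC[C@H](CC(OC)OC)[C@H](C(=O)O)C1OCCO1 | intermediate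
12 | (2S,3R)-3-(2,2-dimethoxyethyl)-2-(1,3-dioxolan-2-yl)-6-hydroxy-6-methyloct-7-enoic acid, both C6 epimers | C=CC(C)(O)CC[C@H](CC(OC)OC)[C@H](C(=O)O)C1OCCO1 | intermediate
13 | (3S,4R)-4-(2,2-dimethoxyethyl)-3-(1,3-dioxolan-2-yl)-7-ethenyl-7-methyloxepan-2-one, both C7 epimers | O=C1OC(C)(C=C)CC[C@H](CC(OC)OC)[C@H]1C2OCCO2 | intermediate
14 | 2-methylidene analogue of 13 (cyclic enol ether) | C=C1OC(C)(C=C)CC[C@H](CC(OC)OC)[C@H]1C2OCCO2 | intermediate
15 | (4Z,8R,9S)-8-(2,2-dimethoxyethyl)-9-(1,3-dioxolan-2-yl)-5-methylcyclonon-4-en-1-one | O=C1CC/C=C(C)\CC[C@H](CC(OC)OC)[C@H]1C2OCCO2 | intermediate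
16 | 2-[(5Z)-9-(2,2-dimethoxyethyl)-6-methyl-2-methylidenecyclonon-5-en-1-yl]-1,3-dioxolane (centres as in 15) | C=C1CC/C=C(C)\CC[C@H](CC(OC)OC)[C@H]1C2OCCO2 | intermediate
17 | [(4Z)-9-(1,3-dioxolan-2-yl)-5-methyl-8-methylidenecyclonon-4-en-1-yl]acetaldehyde (centres as in 15) | C=C1CC/C=C(C)\CC[C@H](CC=O)[C@H]1C2OCCO2 | intermediate
18 | [(4Z)-9-(1,3-dioxolan-2-yl)-5-methyl-8-methylidenecyclonon-4-en-1-yl]acetic acid (centres as in 15) | C=C1CC/C=C(C)\CC[C@H](CC(=O)O)[C@H]1C2OCCO2 | intermediate
19 | trans-fused hydroxy lactone (C3 carbonyl, C1 lactol as both epimers, Z C7=C8, C11 methylidene) | C=C1CC/C=C(C)\CC[C@@H]2CC(=O)OC(O)[C@@H]12 | intermediate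
20 | (7S)-7-hydroperoxide of the lactone with Z C8=C9 | C=C1C/C=C\[C@@](C)(OO)CC[C@@H]2CC(=O)OC(O)[C@@H]12 | intermediate
21 | (7S)-7-hydroxy lactone with Z C8=C9 | C=C1C/C=C\[C@@](C)(O)CC[C@@H]2CC(=O)OC(O)[C@@H]12 | intermediate
22 | 1-O,7-O-bis(triethylsilyl) derivative of 21 | C=C1C/C=C\[C@@](C)(O[Si](CC)(CC)CC)CC[C@@H]2CC(=O)OC(O[Si](CC)(CC)CC)[C@@H]12 | intermediate
23 | C3 lactol of 22 | C=C1C/C=C\[C@@](C)(O[Si](CC)(CC)CC)CC[C@@H]2CC(O)OC(O[Si](CC)(CC)CC)[C@@H]12 | intermediate
24 | C3=C4 enol ether (2-silyloxy-3,4-dihydro-2H-pyran) | C=C1C/C=C\[C@@](C)(O[Si](CC)(CC)CC)CC[C@@H]2C=COC(O[Si](CC)(CC)CC)[C@@H]12 | intermediate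
25 | 3,4-dibromide of 24 | C=C1C/C=C\[C@@](C)(O[Si](CC)(CC)CC)CC[C@@H]2C(Br)C(Br)OC(O[Si](CC)(CC)CC)[C@@H]12 | intermediate
26 | 4-bromo enol ether | C=C1C/C=C\[C@@](C)(O[Si](CC)(CC)CC)CC[C@@H]2C(Br)=COC(O[Si](CC)(CC)CC)[C@@H]12 | intermediate
27 | (R)-2,2-dimethyl-1,3-dioxolane-4-carbaldehyde | O=C[C@H]1COC(C)(C)O1 | starting material
28 | (S)-2,2-dimethyl-4-(2-methylprop-1-en-1-yl)-1,3-dioxolane | CC(C)=C[C@H]1COC(C)(C)O1 | intermediate
29 | (S)-4-methylpent-3-ene-1,2-diol | CC(C)=C[C@H](O)CO | intermediate
30 | (S)-1,2-bis(tert-butyldimethylsilyloxy)-4-methylpent-3-ene | CC(C)=C[C@H](O[Si](C)(C)C(C)(C)C)CO[Si](C)(C)C(C)(C)C | intermediate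
31 | (S)-2-(tert-butyldimethylsilyloxy)-4-methylpent-3-en-1-ol | CC(C)=C[C@H](O[Si](C)(C)C(C)(C)C)CO | intermediate
32 | (2R)-2-(tert-butyldimethylsilyloxy)-2-[(2R)-3,3-dimethyloxiran-2-yl]ethan-1-ol | OC[C@@H](O[Si](C)(C)C(C)(C)C)[C@H]1OC1(C)C | intermediate
33 | (2S)-2-(tert-butyldimethylsilyloxy)-2-[(2R)-3,3-dimethyloxiran-2-yl]acetaldehyde | O=C[C@@H](O[Si](C)(C)C(C)(C)C)[C@H]1OC1(C)C | intermediate
34 | 4-lithio enol ether | C=C1C/C=C\[C@@](C)(O[Si](CC)(CC)CC)CC[C@@H]2C([Li])=COC(O[Si](CC)(CC)CC)[C@@H]12 | intermediate
35 | (12R,13R,14R) C12 carbinol, C13 silyl ether, C1 and C7 triethylsilyl ethers | C=C1C/C=C\[C@@](C)(O[Si](CC)(CC)CC)CC[C@@H]2C([C@@H](O)[C@@H](O[Si](C)(C)C(C)(C)C)[C@H]3OC3(C)C)=COC(O[Si](CC)(CC)CC)[C@@H]12 | intermediate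
36 | tetraol (C1 lactol, C7, C12, C13 hydroxyls) | C=C1C/C=C\[C@@](C)(O)CC[C@@H]2C([C@@H](O)[C@@H](O)[C@H]3OC3(C)C)=COC(O)[C@@H]12 | intermediate
37 | (1R)-1,12,13-triacetate with free C7 hydroxyl and Z C8=C9 | C=C1C/C=C\[C@@](C)(O)CC[C@@H]2C([C@@H](OC(C)=O)[C@@H](OC(C)=O)[C@H]3OC3(C)C)=CO[C@H](OC(C)=O)[C@@H]12 | intermediate
38 | CNP0134792.1, (1R,4aS,7S,8R,9R,11aR,12R,13R,14R) | C=C1C[C@H]2O[C@H]2[C@@](C)(O)CC[C@@H]2C([C@@H](OC(C)=O)[C@@H](OC(C)=O)[C@H]3OC3(C)C)=CO[C@H](OC(C)=O)[C@@H]12 | target

## Step count and least certain steps

Total: 24 steps. Longest linear sequence: 18 steps (steps 1–15 and 22–24, from methacrolein); the aldehyde 33 takes 6 steps (16–21).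

**Step 8 (key step).** The exocyclic enol ether 14 may migrate into the ring under traces of acid or titanium residues before the shift, or the bridged transition state may be reached only at temperatures at which 14 and its acetals fragment, so that the expansion stalls. Fallback: the ring is closed by olefin metathesis instead. Setting out from keto acid 11, Wittig methylenation of the C7 ketone (Ph3P=CH2) gives the isopropenyl acid F1, coupling with N,O-dimethylhydroxylamine gives the Weinreb amide F2, and but-3-enylmagnesium bromide gives the dienone F3. Ring-closing metathesis with the second-generation Hoveyda–Grubbs catalyst at high dilution forms C7=C8 and comes back to the route at ketone 15; either olefin geometry is acceptable.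

**Step 12.** Hydrogen may be abstracted from C6 or from the C7 methyl group instead of C9, the new olefin may form with E geometry, or oxygen may attack the other face of the flexible ring.

**Step 7.** Acylation of the tertiary allylic hydroxyl may be too slow, so that N-acylurea formation, oligomerisation or ionisation of the allylic alcohol take over. Fallback: the acyl group is activated before the carbinol exists. Setting out from keto acid 11, esterification with 2,2,2-trifluoroethanol gives the activated ester F4. Addition of the vinylcerium reagent to the ketone at −78 °C and warming lets the tertiary alkoxide displace trifluoroethoxide intramolecularly, which comes back at lactone 13.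

**Step 2.** The dienyl acetal may hydrolyse in the acidic aqueous medium (the freed dienal would itself enter iminium catalysis), and enantiopurity erodes if endo/exo selectivity is low. Fallback: Lewis acid catalysis under anhydrous conditions. Setting out from diene 4, cycloaddition with 3-acryloyl-1,3-oxazolidin-2-one, catalysed by the Cu(SbF6)2 complex of a tert-butyl-bis(oxazoline) (divalent copper; ligand enantiomer matched to the required sense), gives the cis imide F5. LiBH4 removes the auxiliary to give the alcohol F6, and Dess–Martin oxidation returns to aldehyde 6.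

**Step 15.** Bromine may also add to the C8=C9 or C11=C19 olefin, or the HBr released may cleave the anomeric silyl acetal. Fallback: the C4–C12 bond is made by an aldol reaction before the enol ether exists, which needs neither halogen nor organolithium. Setting out from lactone 22, the lithium enolate (LiN(i-Pr)2, −78 °C) adds to aldehyde 33 to give the β-hydroxy lactone F7 (Felkin–Anh at C12; C4 is flattened later). Et3SiCl and imidazole give the silyl ether F8, i-Bu2AlH gives the lactol F9, and MsCl/Et3N gives the enol ether F10. The conditions of step 23 remove all silyl groups and acetylate, coming back at triacetate 37.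

**Step 22.** Facial selectivity at the aldehyde may be poor (Felkin–Anh against chelation), or the vinyllithium may deprotonate the α-silyloxy aldehyde. Fallback: an oxidation–reduction sequence. Setting out from 35 obtained as a C12 epimer mixture, Dess–Martin oxidation gives the vinylogous ester ketone F11, and Corey–Bakshi–Shibata reduction (oxazaborolidine enantiomer matched to 12R, catecholborane) returns to 35 as the 12R carbinol.

## Further compounds

F1 | step 8 | 3-(2,2-dimethoxyethyl)-2-(1,3-dioxolan-2-yl)-6-methylhept-6-enoic acid (centres as in 11) | C=C(C)CC[C@H](CC(OC)OC)[C@H](C(=O)O)C1OCCO1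
F2 | step 8 | N-methoxy-N-methylamide of F1 | C=C(C)CC[C@H](CC(OC)OC)[C@H](C(=O)N(C)OC)C1OCCO1
F3 | step 8 | but-3-enyl ketone from F2 (dienone for metathesis) | C=C(C)CC[C@H](CC(OC)OC)[C@H](C(=O)CCC=C)C1OCCO1
F4 | step 7 | 2,2,2-trifluoroethyl ester of 11 | CC(=O)CC[C@H](CC(OC)OC)[C@H](C(=O)OCC(F)(F)F)C1OCCO1
F5 | step 2 | cis N-acyl oxazolidinone cycloadduct | CC1=C[C@H](C2OCCO2)[C@H](C(=O)N2CCOC2=O)CC1
F6 | step 2 | cis primary alcohol from F5 | CC1=C[C@H](C2OCCO2)[C@H](CO)CC1
F7 | step 15 | β-hydroxy lactone (aldol adduct of 22 and 33) | C=C1C/C=C\[C@@](C)(O[Si](CC)(CC)CC)CC[C@@H]2C([C@@H](O)[C@@H](O[Si](C)(C)C(C)(C)C)[C@H]3OC3(C)C)C(=O)OC(O[Si](CC)(CC)CC)[C@@H]12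
F8 | step 15 | C12 triethylsilyl ether of F7 | C=C1C/C=C\[C@@](C)(O[Si](CC)(CC)CC)CC[C@@H]2C([C@@H](O[Si](CC)(CC)CC)[C@@H](O[Si](C)(C)C(C)(C)C)[C@H]3OC3(C)C)C(=O)OC(O[Si](CC)(CC)CC)[C@@H]12
F9 | step 15 | C3 lactol of F8 | C=C1C/C=C\[C@@](C)(O[Si](CC)(CC)CC)CC[C@@H]2C([C@@H](O[Si](CC)(CC)CC)[C@@H](O[Si](C)(C)C(C)(C)C)[C@H]3OC3(C)C)C(O)OC(O[Si](CC)(CC)CC)[C@@H]12
F10 | step 15 | enol ether with C12 triethylsilyl ether | C=C1C/C=C\[C@@](C)(O[Si](CC)(CC)CC)CC[C@@H]2C([C@@H](O[Si](CC)(CC)CC)[C@@H](O[Si](C)(C)C(C)(C)C)[C@H]3OC3(C)C)=COC(O[Si](CC)(CC)CC)[C@@H]12
F11 | step 22 | C12 ketone of 35 | C=C1C/C=C\[C@@](C)(O[Si](CC)(CC)CC)CC[C@@H]2C(C(=O)[C@@H](O[Si](C)(C)C(C)(C)C)[C@H]3OC3(C)C)=COC(O[Si](CC)(CC)CC)[C@@H]12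
A1 | alternative 1 | methyl 2-methoxy-3,4-dihydro-2H-pyran-5-carboxylate carrying a ketal-protected silylpropargyl ketone arm and a butenyl arm | COC(=O)C1=CO[C@H](OC)[C@@H](C2(CC#C[Si](C)(C)C)OCCO2)[C@@H]1CCC=C
A2 | alternative 2 | syn epoxy carbinol bicycle with C4 methyl ester and C1 methyl acetal | C=C1C[C@H]2O[C@H]2[C@@](C)(O)CC[C@@H]2C(C(=O)OC)=CO[C@H](OC)[C@@H]12
A3 | alternative 3 | trans-2-vinylcyclononenecarboxylic acid with C7 triethylsilyl ether | OC(=O)[C@H]1C(=C)C/C=C\[C@@](C)(O[Si](CC)(CC)CC)CC[C@@H]1C=C
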